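**Plan**

1. Cuts: the furanone is opened across O1–C2 and C3=C4 (α-hydroxy ketone plus Ph3P=C=C=O). The chain alkene C(CH2OH)=CH is cut at its C=C bond and its C–CH2OH bond into a phosphonium salt, a five-carbon aldehyde and formaldehyde. The E methyl alkene is cut at its C–CH3 bond and at the C–C bond on its ring side (dihydropyran, alkyl iodide, MeMgBr), and the ring–vinyl bond is cut last, back to a cyclohexane-1,3-dione.
2. Enabling feature: the acyclic trisubstituted alkene C(CH2OH)=CH–CH2 attached to C5 of the furanone ring has its hydroxymethyl carbon cis to the CH2 that leads to that ring carbon. This is the geometry a β-oxido phosphonium ylide gives when it is trapped with formaldehyde.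
3. Forward order: the cyclohexene ring comes from the dione and is extended (vinyl, then the dihydropyran carbons, then methyl) to the phosphonium salt. The aldehyde comes from 2-deoxy-D-ribose, the three components are joined in one flask, and the furanone ring, the only ring made, is closed last.
4. Stereochemistry: ring carbinol (S) from a CBS reduction; furanone C5 (S) from C3 of 2-deoxy-D-ribose (its C4 is later oxidised away); E alkene from retention in the nickel coupling; Z hydroxymethyl alkene from the β-oxido ylide sequence.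

Key step: step 16

Remark: formaldehyde is charged as dry paraformaldehyde and is assumed to depolymerise under the basic conditions of the coupling; 2-deoxy-D-ribose is drawn open-chain.

**Route**

Step 1
Reactants: 1 4,4-dimethylcyclohexane-1,3-dione
Product: 2 2,4,4-trimethylcyclohexane-1,3-dione
Conditions: MeI, KOH, MeOH/H2O, 65 °C
Reagents that add atoms: iodomethane, CI
Why: C-alkylation of the cyclic 1,3-dione enolate at the carbon between the two carbonyls, the standard entry to 2-alkylcyclohexane-1,3-diones.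

Step 2
Reactants: 2 2,4,4-trimethylcyclohexane-1,3-dione
Product: 3 3-(2-methylpropoxy)-2,6,6-trimethylcyclohex-2-en-1-one
Conditions: i-BuOH, p-toluenesulfonic acid (cat.), toluene, reflux (Dean–Stark)
Reagents that add atoms: 2-methylpropan-1-ol, CC(C)CO
Why: Acid-catalysed vinylogous ester formation should take place at the carbonyl remote from the gem-dimethyl group, which leaves the hindered carbonyl as the ketone.

Step 3
Reactants: 3 3-(2-methylpropoxy)-2,6,6-trimethylcyclohex-2-en-1-one
Product: 5 2,4,4-trimethyl-3-vinylcyclohex-2-en-1-one, via bromomagnesium carbinolate 4 (not isolated)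
Conditions: CH2=CHMgBr, THF, 0 °C → rt; then 1 M HCl, rt
Reagents that add atoms: vinylmagnesium bromide, C=C[Mg]Br; water, O
Why: Stork–Danheiser alkylative carbonyl transposition, in which 1,2-addition of the small vinyl Grignard reagent to the vinylogous ester carbonyl is followed by acid hydrolysis of the enol ether with loss of water, so that the carbonyl moves to the former alkoxy carbon.

Step 4
Reactants: 5 2,4,4-trimethyl-3-vinylcyclohex-2-en-1-one
Product: 6 (1S)-2,4,4-trimethyl-3-vinylcyclohex-2-en-1-ol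
Conditions: (R)-2-methyl-CBS-oxazaborolidine [(3aR)-1-methyl-3,3-diphenyltetrahydro-1H,3H-pyrrolo[1,2-c][1,3,2]oxazaborole] (20 mol%), catecholborane, toluene, −78 °C; then MeOH/H2O
Reagents that add atoms: none
Why: Corey–Bakshi–Shibata reduction, in which the (R)-oxazaborolidine treats the fully substituted alkene carbon as the large group and the ring CH2 as the small one and so should deliver hydride to the face that gives the (S)-allylic alcohol, while catecholborane at −78 °C leaves the vinyl group alone.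

Step 5
Reactants: 6 (1S)-2,4,4-trimethyl-3-vinylcyclohex-2-en-1-ol
Product: 7 tert-butyldimethylsilyl ether of 6
Conditions: TBSCl, imidazole, DMF, rt
Reagents that add atoms: tert-butyldimethylsilyl chloride, CC(C)(C)[Si](C)(C)Cl
Why: Imidazole-promoted silylation of a secondary alcohol, which gives an ether that withstands the organolithium, Grignard and ylide steps that follow.

Step 6
Reactants: 7 tert-butyldimethylsilyl ether of 6
Product: 9 2-[(3S)-3-(tert-butyldimethylsilyloxy)-2,6,6-trimethylcyclohex-1-en-1-yl]ethan-1-ol, via alkyl-9-BBN borane 8 (not isolated)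
Conditions: 9-BBN (9-borabicyclo[3.3.1]nonane), THF, 0 °C → rt; then NaOH, H2O2, 0 °C → rt
Reagents that add atoms: hydrogen peroxide, OO
Why: Anti-Markovnikov hydroboration–oxidation, in which the bulky borane adds only to the monosubstituted vinyl terminus and not to the tetrasubstituted ring alkene.

Step 7
Reactants: 9 2-[(3S)-3-(tert-butyldimethylsilyloxy)-2,6,6-trimethylcyclohex-1-en-1-yl]ethan-1-ol
Product: 10 tert-butyl{[(1S)-3-(2-iodoethyl)-2,4,4-trimethylcyclohex-2-en-1-yl]oxy}dimethylsilane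
Conditions: I2, PPh3, imidazole, CH2Cl2, 0 °C → rt
Reagents that add atoms: iodine, II
Why: Appel-type iodination of a primary alcohol under neutral conditions that the allylic silyl ether tolerates.

Step 8
Reactants: 10 tert-butyl{[(1S)-3-(2-iodoethyl)-2,4,4-trimethylcyclohex-2-en-1-yl]oxy}dimethylsilane; 11 3,4-dihydro-2H-pyran
Product: 13 6-{2-[(3S)-3-(tert-butyldimethylsilyloxy)-2,6,6-trimethylcyclohex-1-en-1-yl]ethyl}-3,4-dihydro-2H-pyran, via 6-lithio-3,4-dihydro-2H-pyran 12 (not isolated)
Conditions: 11, t-BuLi, THF/pentane, −78 → 0 °C; then 10, THF, −30 °C → rt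
Reagents that add atoms: none
Why: α-Lithiation of the cyclic enol ether followed by SN2 alkylation of the alkenyllithium with the primary iodide, a known way to 6-alkyl dihydropyrans that also works with homoallylic iodides.

Step 9
Reactants: 13 6-{2-[(3S)-3-(tert-butyldimethylsilyloxy)-2,6,6-trimethylcyclohex-1-en-1-yl]ethyl}-3,4-dihydro-2H-pyran
Product: 14 (4E)-7-[(3S)-3-(tert-butyldimethylsilyloxy)-2,6,6-trimethylcyclohex-1-en-1-yl]-5-methylhept-4-en-1-ol
Conditions: MeMgBr (3 equiv), NiCl2(PPh3)2 (10 mol%), toluene, 70 °C; then aq. NH4Cl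
Reagents that add atoms: methylmagnesium bromide, C[Mg]Br
Why: Wenkert-type nickel-catalysed coupling of an enol ether with a Grignard reagent, in which zerovalent nickel inserts into the alkenyl C–O bond and methyl replaces oxygen with retention, so the ring-bearing chain and the hydroxypropyl chain should end up trans (E).

Step 10
Reactants: 14 (4E)-7-[(3S)-3-(tert-butyldimethylsilyloxy)-2,6,6-trimethylcyclohex-1-en-1-yl]-5-methylhept-4-en-1-ol
Product: 15 tert-butyl{[(1S)-3-[(3E)-7-iodo-3-methylhept-3-en-1-yl]-2,4,4-trimethylcyclohex-2-en-1-yl]oxy}dimethylsilane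
Conditions: I2, PPh3, imidazole, CH2Cl2, 0 °C → rt
Reagents that add atoms: iodine, II
Why: Appel-type iodination of the primary alcohol, which does not touch the trisubstituted alkene or the silyl ether.

Step 11
Reactants: 15 tert-butyl{[(1S)-3-[(3E)-7-iodo-3-methylhept-3-en-1-yl]-2,4,4-trimethylcyclohex-2-en-1-yl]oxy}dimethylsilane
Product: 16 {(4E)-7-[(3S)-3-(tert-butyldimethylsilyloxy)-2,6,6-trimethylcyclohex-1-en-1-yl]-5-methylhept-4-en-1-yl}triphenylphosphonium iodide
Conditions: PPh3, i-Pr2NEt (cat.), MeCN, 80 °C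
Reagents that add atoms: triphenylphosphine, c1ccc(cc1)P(c1ccccc1)c1ccccc1
Why: SN2 quaternisation of triphenylphosphine by an unhindered primary iodide, with a trace of amine to keep the medium from turning acidic towards the silyl ether.

Step 12
Reactants: 17 2-deoxy-D-ribose
Product: 18 (2R,3S)-4-(1,3-dithian-2-yl)butane-1,2,3-triol
Conditions: HS(CH2)3SH, conc. HCl, 0 °C → rt
Reagents that add atoms: propane-1,3-dithiol, SCCCS
Why: Acid-catalysed dithioacetalisation traps the aldehyde of the lactol equilibrium and frees the acyclic triol without touching either stereocentre.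

Step 13
Reactants: 18 (2R,3S)-4-(1,3-dithian-2-yl)butane-1,2,3-triol
Product: 19 (1S)-1-[(4R)-2,2-dimethyl-1,3-dioxolan-4-yl]-2-(1,3-dithian-2-yl)ethan-1-ol
Conditions: Me2C(OMe)2, p-toluenesulfonic acid (cat.), CH2Cl2, 0 °C
Reagents that add atoms: 2,2-dimethoxypropane, COC(C)(C)OC
Why: Acid-catalysed transacetalisation favours the dioxolane of the terminal 1,2-diol, which leaves the hydroxyl that will become the furanone ring oxygen free.

Step 14
Reactants: 19 (1S)-1-[(4R)-2,2-dimethyl-1,3-dioxolan-4-yl]-2-(1,3-dithian-2-yl)ethan-1-ol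
Product: 20 2-{(2S)-2-[(4R)-2,2-dimethyl-1,3-dioxolan-4-yl]-2-[(4-methoxybenzyl)oxy]ethyl}-1,3-dithiane
Conditions: NaH, PMBCl, n-Bu4NI (cat.), THF/DMF, 0 °C → rt
Reagents that add atoms: 4-methoxybenzyl chloride, COc1ccc(CCl)cc1
Why: Williamson etherification of the secondary alkoxide, giving an ether that survives alkyllithium bases and can later be removed oxidatively.

Step 15
Reactants: 20 2-{(2S)-2-[(4R)-2,2-dimethyl-1,3-dioxolan-4-yl]-2-[(4-methoxybenzyl)oxy]ethyl}-1,3-dithiane
Product: 21 (3S)-3-[(4R)-2,2-dimethyl-1,3-dioxolan-4-yl]-3-[(4-methoxybenzyl)oxy]propanal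
Conditions: MeI, CaCO3, MeCN/H2O, 45 °C
Reagents that add atoms: water, O
Why: Alkylative dithioacetal hydrolysis (S-methylation, then attack of water) under CaCO3 buffering, neutral enough to keep the acetonide, the PMB ether and the β-alkoxy aldehyde intact.

Step 16
Reactants: 16 {(4E)-7-[(3S)-3-(tert-butyldimethylsilyloxy)-2,6,6-trimethylcyclohex-1-en-1-yl]-5-methylhept-4-en-1-yl}triphenylphosphonium iodide; 21 (3S)-3-[(4R)-2,2-dimethyl-1,3-dioxolan-4-yl]-3-[(4-methoxybenzyl)oxy]propanal; 22 formaldehyde (charged as paraformaldehyde)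
Product: 27 Z-hydroxymethyl triene acetonide, via phosphorus ylide 23 (not isolated), via lithium betaine 24 (not isolated), via beta-oxido ylide 25 (not isolated), via formaldehyde adduct 26 (not isolated)
Conditions: n-BuLi, THF, 0 °C; 21, −78 °C; sec-BuLi, −78 → −25 °C; (CH2O)n, 0 °C → rt; aq. NH4Cl
Reagents that add atoms: none
Why: n-BuLi converts 16 into the non-stabilised ylide 23, which adds to aldehyde 21 at −78 °C to give the lithium-halide-complexed betaine 24; sec-BuLi then removes the remaining proton alpha to phosphorus to give the β-oxido ylide 25, whose carbanion carbon adds formaldehyde to give 26, and loss of Ph3P=O through the lithium alkoxide that came from 21 forms the C=C bond while the formaldehyde carbon stays as CH2OH. The closest known reaction type is the β-oxido ylide (SCOOPY) variant of the Wittig reaction with formaldehyde as second electrophile, which gives 2-substituted (Z)-alk-2-en-1-ols whose hydroxymethyl group lies cis to the substituent brought in by the first aldehyde. No ring is closed and no stereocentre is created in the product: the transient centres of 24 and 26 disappear on elimination, and the ring carbinol carbon, the PMB-ether carbon and the dioxolane carbon are spectators. The step needs addition to the aldehyde to outrun its enolisation and β-elimination of the PMB-oxy group, which the low temperature, the reactive non-stabilised ylide and the purely ether-type protection of 21 should secure. It also needs elimination through the first-formed alkoxide instead of the new primary one, and a single alkene geometry; both should follow from the chelated lithium alkoxide of the betaine, which fixes the configuration at the phosphorus-bearing carbon when formaldehyde adds and is the oxygen that leaves with phosphorus.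

Step 17
Reactants: 27 Z-hydroxymethyl triene acetonide
Product: 28 Z-triene tetraol mono-TBS mono-PMB ether (triol 28)
Conditions: AcOH/THF/H2O (3:1:1), 40 °C
Reagents that add atoms: none
Why: Acid-catalysed acetal hydrolysis, in which the terminal isopropylidene acetal should be cleaved by aqueous acetic acid faster than the hindered secondary silyl ether or the PMB ether.

Step 18
Reactants: 28 triol
Product: 29 bis-primary TBS ether with free secondary alcohol
Conditions: TBSCl (2.2 equiv), imidazole, CH2Cl2, −20 → 0 °C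
Reagents that add atoms: tert-butyldimethylsilyl chloride, CC(C)(C)[Si](C)(C)Cl
Why: Chemoselective silylation, in which the two primary hydroxyls (allylic and diol terminus) react much faster than the secondary hydroxyl flanked by the PMB-ether carbon.

Step 19
Reactants: 29 bis-primary TBS ether with free secondary alcohol
Product: 30 α-PMB-oxy α'-silyloxy ketone
Conditions: Dess–Martin periodinane, pyridine, CH2Cl2, 0 °C → rt
Reagents that add atoms: none
Why: Dess–Martin oxidation of the only free alcohol under non-basic buffered conditions, which should not epimerise the ether-bearing carbon next to the new ketone.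

Step 20
Reactants: 30 α-PMB-oxy α'-silyloxy ketone
Product: 31 (3S)-α-hydroxy ketone
Conditions: DDQ (2,3-dichloro-5,6-dicyano-1,4-benzoquinone), CH2Cl2/pH 7 buffer, 0 °C
Reagents that add atoms: none
Why: Oxidative cleavage of the 4-methoxybenzyl ether by hydride abstraction from the electron-rich benzylic position and hydrolysis of the oxocarbenium ion, under conditions that leave silyl ethers and trisubstituted alkenes alone.

Step 21
Reactants: 31 (3S)-α-hydroxy ketone
Product: 33 tris-TBS furanone, via phosphoranylidene acetate 32 (not isolated)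
Conditions: Ph3P=C=C=O, toluene, 80 °C
Reagents that add atoms: (triphenylphosphoranylidene)ketene, O=C=C=P(c1ccccc1)(c1ccccc1)c1ccccc1
Why: Bestmann butenolide synthesis, in which the hydroxyl adds to the ketenylidene phosphorane to give the ester ylide 32, which closes by intramolecular Wittig olefination onto the neighbouring ketone without involving the C5 stereocentre.

Step 22
Reactants: 33 tris-TBS furanone
Product: 34 CNP0330392.1
Conditions: HF·pyridine, pyridine, THF, 0 °C → rt
Reagents that add atoms: none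
Why: Fluoride-mediated desilylation under buffered, weakly acidic conditions should remove all three silyl groups without opening the furanone, epimerising its C5 or ionising the allylic alcohols.

**Compound list**

1 | 4,4-dimethylcyclohexane-1,3-dione | CC1(C)CCC(=O)CC1=O | starting material
2 | 2,4,4-trimethylcyclohexane-1,3-dione | CC1C(=O)CCC(C)(C)C1=O | intermediate
3 | 3-(2-methylpropoxy)-2,6,6-trimethylcyclohex-2-en-1-one | CC1=C(OCC(C)C)CCC(C)(C)C1=O | intermediate
4 | bromomagnesium 3-(2-methylpropoxy)-2,6,6-trimethyl-1-vinylcyclohex-2-en-1-olate | CC1=C(OCC(C)C)CCC(C)(C)C1(C=C)O[Mg]Br | intermediate (not isolated)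
5 | 2,4,4-trimethyl-3-vinylcyclohex-2-en-1-one | CC1=C(C=C)C(C)(C)CCC1=O | intermediate
6 | (1S)-2,4,4-trimethyl-3-vinylcyclohex-2-en-1-ol | CC1=C(C=C)C(C)(C)CC[C@@H]1O | intermediate
7 | tert-butyl(dimethyl){[(1S)-2,4,4-trimethyl-3-vinylcyclohex-2-en-1-yl]oxy}silane | CC1=C(C=C)C(C)(C)CC[C@@H]1O[Si](C)(C)C(C)(C)C | intermediate
8 | 9-{2-[(3S)-3-(tert-butyldimethylsilyloxy)-2,6,6-trimethylcyclohex-1-en-1-yl]ethyl}-9-borabicyclo[3.3.1]nonane | CC1=C(CCB2C3CCCC2CCC3)C(C)(C)CC[C@@H]1O[Si](C)(C)C(C)(C)C | intermediate (not isolated)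
9 | 2-[(3S)-3-(tert-butyldimethylsilyloxy)-2,6,6-trimethylcyclohex-1-en-1-yl]ethan-1-ol | CC1=C(CCO)C(C)(C)CC[C@@H]1O[Si](C)(C)C(C)(C)C | intermediate
10 | tert-butyl{[(1S)-3-(2-iodoethyl)-2,4,4-trimethylcyclohex-2-en-1-yl]oxy}dimethylsilane | CC1=C(CCI)C(C)(C)CC[C@@H]1O[Si](C)(C)C(C)(C)C | intermediate
11 | 3,4-dihydro-2H-pyran | C1=COCCC1 | starting material
12 | 6-lithio-3,4-dihydro-2H-pyran | [Li]C1=CCCCO1 | intermediate (not isolated)
13 | 6-{2-[(3S)-3-(tert-butyldimethylsilyloxy)-2,6,6-trimethylcyclohex-1-en-1-yl]ethyl}-3,4-dihydro-2H-pyran | CC1=C(CCC2=CCCCO2)C(C)(C)CC[C@@H]1O[Si](C)(C)C(C)(C)C | intermediate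
14 | (4E)-7-[(3S)-3-(tert-butyldimethylsilyloxy)-2,6,6-trimethylcyclohex-1-en-1-yl]-5-methylhept-4-en-1-ol | CC1=C(CC/C(C)=C/CCCO)C(C)(C)CC[C@@H]1O[Si](C)(C)C(C)(C)C | intermediate
15 | tert-butyl{[(1S)-3-[(3E)-7-iodo-3-methylhept-3-en-1-yl]-2,4,4-trimethylcyclohex-2-en-1-yl]oxy}dimethylsilane | CC1=C(CC/C(C)=C/CCCI)C(C)(C)CC[C@@H]1O[Si](C)(C)C(C)(C)C | intermediate
16 | {(4E)-7-[(3S)-3-(tert-butyldimethylsilyloxy)-2,6,6-trimethylcyclohex-1-en-1-yl]-5-methylhept-4-en-1-yl}triphenylphosphonium iodide | CC1=C(CC/C(C)=C/CCC[P+](c2ccccc2)(c2ccccc2)c2ccccc2)C(C)(C)CC[C@@H]1O[Si](C)(C)C(C)(C)C.[I-] | intermediate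
17 | 2-deoxy-D-ribose, (3S,4R)-3,4,5-trihydroxypentanal drawn open-chain | O=CC[C@H](O)[C@H](O)CO | starting material
18 | (2R,3S)-4-(1,3-dithian-2-yl)butane-1,2,3-triol | C1CSC(C[C@H](O)[C@H](O)CO)SC1 | intermediate
19 | (1S)-1-[(4R)-2,2-dimethyl-1,3-dioxolan-4-yl]-2-(1,3-dithian-2-yl)ethan-1-ol | C1CSC(C[C@H](O)[C@H]2COC(C)(C)O2)SC1 | intermediate
20 | 2-{(2S)-2-[(4R)-2,2-dimethyl-1,3-dioxolan-4-yl]-2-[(4-methoxybenzyl)oxy]ethyl}-1,3-dithiane | C1CSC(C[C@@H]([C@H]2COC(C)(C)O2)OCc2ccc(OC)cc2)SC1 | intermediate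
21 | (3S)-3-[(4R)-2,2-dimethyl-1,3-dioxolan-4-yl]-3-[(4-methoxybenzyl)oxy]propanal | O=CC[C@@H]([C@H]1COC(C)(C)O1)OCc1ccc(OC)cc1 | intermediate
22 | formaldehyde | C=O | starting material
23 | ylide of 16, {(4E)-7-[(3S)-3-(tert-butyldimethylsilyloxy)-2,6,6-trimethylcyclohex-1-en-1-yl]-5-methylhept-4-en-1-ylidene}triphenylphosphorane | CC1=C(CC/C(C)=C/CCC=P(c2ccccc2)(c2ccccc2)c2ccccc2)C(C)(C)CC[C@@H]1O[Si](C)(C)C(C)(C)C | intermediate (not isolated)
24 | lithium iodide adduct of the betaine from 23 and 21 (β-oxido phosphonium, the two new centres transient and not drawn) | CC1=C(CC/C(C)=C/CCC(C([O-])C[C@@H]([C@H]2COC(C)(C)O2)OCc2ccc(OC)cc2)[P+](c2ccccc2)(c2ccccc2)c2ccccc2)C(C)(C)CC[C@@H]1O[Si](C)(C)C(C)(C)C.[Li+].[I-] | intermediate (not isolated)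
25 | lithium β-oxido ylide from 24 | CC1=C(CC/C(C)=C/CCC(C([O-])C[C@@H]([C@H]2COC(C)(C)O2)OCc2ccc(OC)cc2)=P(c2ccccc2)(c2ccccc2)c2ccccc2)C(C)(C)CC[C@@H]1O[Si](C)(C)C(C)(C)C.[Li+] | intermediate (not isolated)
26 | formaldehyde adduct of 25 (dioxido phosphonium, lithium salt) | CC1=C(CC/C(C)=C/CCC(C[O-])(C([O-])C[C@@H]([C@H]2COC(C)(C)O2)OCc2ccc(OC)cc2)[P+](c2ccccc2)(c2ccccc2)c2ccccc2)C(C)(C)CC[C@@H]1O[Si](C)(C)C(C)(C)C.[Li+] | intermediate (not isolated)
27 | (2Z,5E)-2-{(3S)-3-[(4R)-2,2-dimethyl-1,3-dioxolan-4-yl]-3-[(4-methoxybenzyl)oxy]propylidene}-6-methyl-8-[(3S)-3-(tert-butyldimethylsilyloxy)-2,6,6-trimethylcyclohex-1-en-1-yl]oct-5-en-1-ol | CC1=C(CC/C(C)=C/CC/C(=C/C[C@@H]([C@H]2COC(C)(C)O2)OCc2ccc(OC)cc2)CO)C(C)(C)CC[C@@H]1O[Si](C)(C)C(C)(C)C | intermediate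
28 | (2R,3S,5Z,9E)-6-(hydroxymethyl)-3-[(4-methoxybenzyl)oxy]-10-methyl-12-[(3S)-3-(tert-butyldimethylsilyloxy)-2,6,6-trimethylcyclohex-1-en-1-yl]dodeca-5,9-diene-1,2-diol | CC1=C(CC/C(C)=C/CC/C(=C/C[C@@H]([C@H](O)CO)OCc2ccc(OC)cc2)CO)C(C)(C)CC[C@@H]1O[Si](C)(C)C(C)(C)C | intermediate
29 | (2R,3S,5Z,9E)-1-(tert-butyldimethylsilyloxy)-6-[(tert-butyldimethylsilyloxy)methyl]-3-[(4-methoxybenzyl)oxy]-10-methyl-12-[(3S)-3-(tert-butyldimethylsilyloxy)-2,6,6-trimethylcyclohex-1-en-1-yl]dodeca-5,9-dien-2-ol | CC1=C(CC/C(C)=C/CC/C(=C/C[C@@H]([C@H](O)CO[Si](C)(C)C(C)(C)C)OCc2ccc(OC)cc2)CO[Si](C)(C)C(C)(C)C)C(C)(C)CC[C@@H]1O[Si](C)(C)C(C)(C)C | intermediate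
30 | (3S,5Z,9E)-1-(tert-butyldimethylsilyloxy)-6-[(tert-butyldimethylsilyloxy)methyl]-3-[(4-methoxybenzyl)oxy]-10-methyl-12-[(3S)-3-(tert-butyldimethylsilyloxy)-2,6,6-trimethylcyclohex-1-en-1-yl]dodeca-5,9-dien-2-one | CC1=C(CC/C(C)=C/CC/C(=C/C[C@@H](C(=O)CO[Si](C)(C)C(C)(C)C)OCc2ccc(OC)cc2)CO[Si](C)(C)C(C)(C)C)C(C)(C)CC[C@@H]1O[Si](C)(C)C(C)(C)C | intermediate
31 | (3S,5Z,9E)-1-(tert-butyldimethylsilyloxy)-6-[(tert-butyldimethylsilyloxy)methyl]-3-hydroxy-10-methyl-12-[(3S)-3-(tert-butyldimethylsilyloxy)-2,6,6-trimethylcyclohex-1-en-1-yl]dodeca-5,9-dien-2-one | CC1=C(CC/C(C)=C/CC/C(=C/C[C@@H](C(=O)CO[Si](C)(C)C(C)(C)C)O)CO[Si](C)(C)C(C)(C)C)C(C)(C)CC[C@@H]1O[Si](C)(C)C(C)(C)C | intermediate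
32 | (triphenylphosphoranylidene)acetate ester of the C3 hydroxyl of 31 | CC1=C(CC/C(C)=C/CC/C(=C/C[C@@H](C(=O)CO[Si](C)(C)C(C)(C)C)OC(=O)C=P(c2ccccc2)(c2ccccc2)c2ccccc2)CO[Si](C)(C)C(C)(C)C)C(C)(C)CC[C@@H]1O[Si](C)(C)C(C)(C)C | intermediate (not isolated)
33 | (5S)-4-[(tert-butyldimethylsilyloxy)methyl]-5-{(2Z,6E)-3-[(tert-butyldimethylsilyloxy)methyl]-7-methyl-9-[(3S)-3-(tert-butyldimethylsilyloxy)-2,6,6-trimethylcyclohex-1-en-1-yl]nona-2,6-dien-1-yl}furan-2(5H)-one | CC1=C(CC/C(C)=C/CC/C(=C/C[C@@H]2OC(=O)C=C2CO[Si](C)(C)C(C)(C)C)CO[Si](C)(C)C(C)(C)C)C(C)(C)CC[C@@H]1O[Si](C)(C)C(C)(C)C | intermediate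
34 | CNP0330392.1, (5S)-4-(hydroxymethyl)-5-{(2Z,6E)-3-(hydroxymethyl)-9-[(3S)-3-hydroxy-2,6,6-trimethylcyclohex-1-en-1-yl]-7-methylnona-2,6-dien-1-yl}furan-2(5H)-one | CC1=C(CC/C(C)=C/CC/C(=C/C[C@@H]2OC(=O)C=C2CO)CO)C(C)(C)CC[C@@H]1O | target

**Count and risks**

Total step count: 22 (steps 1–11 phosphonium salt, steps 12–15 aldehyde, step 16 union, steps 17–22 endgame).
Longest linear sequence: 18 steps (steps 1–11 and 16–22).

Steps most likely to fail:

Step 16. The basic ylide may deprotonate the aldehyde alpha to the carbonyl, with loss of the PMB-oxy group. The betaine may be only partly converted into the β-oxido ylide, or may collapse to the simple cis-disubstituted alkene. Elimination may also run through the new primary alkoxide, or the geometry may leak. The fallback sets out from 10 (and uses 21) and comes back at 27. 2,3-Dihydrofuran is lithiated at C5 (t-BuLi, THF) to 5-lithio-2,3-dihydrofuran F1, which is alkylated by iodide 10 to give the 5-alkyl-2,3-dihydrofuran F2. The same NiCl2(PPh3)2/MeMgBr opening gives the (3E)-homoallylic alcohol F3, one carbon shorter than 14, and I2/PPh3/imidazole gives the homoallylic iodide F4. Commercial methyl bis(2,2,2-trifluoroethyl)phosphonoacetate is alkylated with F4 (NaH, DMF) to the α-substituted phosphonate F5. Still–Gennari olefination of F5 with aldehyde 21 (KN(SiMe3)2, 18-crown-6, THF, −78 °C) should give the Z enoate F6, with the ester cis to the CH2 that leads to the PMB-ether carbon. Reduction of the ester with i-Bu2AlH (CH2Cl2, −78 °C) gives 27.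

Step 9. Insertion of zerovalent nickel into the C–O bond of the six-membered enol ether may be slow, the alkene geometry may erode on prolonged heating, and the allylic silyl ether may be attacked. The fallback sets out from 7 and comes back at 14. Compound 7 is hydroborated with 9-BBN to borane 8 as in step 6 but not oxidised. Aqueous K3PO4, Pd(dppf)Cl2, AsPh3 and (4E)-5-iodohex-4-en-1-ol F7 are added (DMF/THF, rt). F7 is prepared from commercial hex-4-yn-1-ol by hydrozirconation with excess Cp2Zr(H)Cl (THF, 50 °C) and iodinolysis with I2. B-alkyl Suzuki–Miyaura coupling with retention at the alkenyl iodide should give 14 directly, bypassing steps 6 to 9.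

Step 21. The carbinol centre next to the ketone may epimerise by enolisation or acyloin shift, a silyl group may migrate to the free hydroxyl before ring closure, and the intramolecular olefination of the flanked ketone may be sluggish. The fallback sets out from 30 and comes back at 33. Ethyl acetate is deprotonated with LiN(i-Pr)2 (THF, −78 °C) to its lithium enolate F8, which adds to ketone 30 to give the β-hydroxy ester F9 as a mixture at the new tertiary carbinol (of no consequence). DDQ (CH2Cl2/pH 7 buffer) followed by pyridinium p-toluenesulfonate in toluene removes the PMB group and closes the β-hydroxy-γ-lactone F10. Dehydration with SOCl2/pyridine (0 °C) towards the acidic CH2 next to the lactone carbonyl should give 33, so a free α-hydroxy ketone is never formed.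

**Further compounds**

F1 | step 16 | 5-lithio-2,3-dihydrofuran | [Li]C1=CCCO1
F2 | step 16 | 5-{2-[(3S)-3-(tert-butyldimethylsilyloxy)-2,6,6-trimethylcyclohex-1-en-1-yl]ethyl}-2,3-dihydrofuran | CC1=C(CCC2=CCCO2)C(C)(C)CC[C@@H]1O[Si](C)(C)C(C)(C)C
F3 | step 16 | (3E)-6-[(3S)-3-(tert-butyldimethylsilyloxy)-2,6,6-trimethylcyclohex-1-en-1-yl]-4-methylhex-3-en-1-ol | CC1=C(CC/C(C)=C/CCO)C(C)(C)CC[C@@H]1O[Si](C)(C)C(C)(C)C
F4 | step 16 | tert-butyl{[(1S)-3-[(3E)-6-iodo-3-methylhex-3-en-1-yl]-2,4,4-trimethylcyclohex-2-en-1-yl]oxy}dimethylsilane | CC1=C(CC/C(C)=C/CCI)C(C)(C)CC[C@@H]1O[Si](C)(C)C(C)(C)C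
F5 | step 16 | methyl (5E)-2-[bis(2,2,2-trifluoroethoxy)phosphoryl]-6-methyl-8-[(3S)-3-(tert-butyldimethylsilyloxy)-2,6,6-trimethylcyclohex-1-en-1-yl]oct-5-enoate | CC1=C(CC/C(C)=C/CCC(C(=O)OC)P(=O)(OCC(F)(F)F)OCC(F)(F)F)C(C)(C)CC[C@@H]1O[Si](C)(C)C(C)(C)C
F6 | step 16 | methyl (2Z,5E)-2-{(3S)-3-[(4R)-2,2-dimethyl-1,3-dioxolan-4-yl]-3-[(4-methoxybenzyl)oxy]propylidene}-6-methyl-8-[(3S)-3-(tert-butyldimethylsilyloxy)-2,6,6-trimethylcyclohex-1-en-1-yl]oct-5-enoate | CC1=C(CC/C(C)=C/CC/C(=C/C[C@@H]([C@H]2COC(C)(C)O2)OCc2ccc(OC)cc2)C(=O)OC)C(C)(C)CC[C@@H]1O[Si](C)(C)C(C)(C)C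
F7 | step 9 | (4E)-5-iodohex-4-en-1-ol | C/C(I)=C\CCCO
F8 | step 21 | lithium 1-ethoxyethen-1-olate (lithium enolate of ethyl acetate) | [Li]OC(=C)OCC
F9 | step 21 | ethyl ester adduct of 30, the 3-hydroxy-3-[(tert-butyldimethylsilyloxy)methyl]-4-[(4-methoxybenzyl)oxy] ester, (4S), mixture at C3 | CC1=C(CC/C(C)=C/CC/C(=C/C[C@@H](C(O)(CC(=O)OCC)CO[Si](C)(C)C(C)(C)C)OCc2ccc(OC)cc2)CO[Si](C)(C)C(C)(C)C)C(C)(C)CC[C@@H]1O[Si](C)(C)C(C)(C)C
F10 | step 21 | (5S)-4-hydroxy-4-[(tert-butyldimethylsilyloxy)methyl]dihydrofuran-2(3H)-one carrying the chain of 33 at C5, mixture at C4 | CC1=C(CC/C(C)=C/CC/C(=C/C[C@@H]2OC(=O)CC2(O)CO[Si](C)(C)C(C)(C)C)CO[Si](C)(C)C(C)(C)C)C(C)(C)CC[C@@H]1O[Si](C)(C)C(C)(C)C
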